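The synthesis rests on cutting ring A away from ring B along C1–C10 and C4–C5. Ring B (C5–C10), with its C6 oxygen, C8 methyl and methylated quaternary C10, is 2,6-dimethyl-1,4-benzoquinone in disguise; the C2 oxygen and the quaternary C4 (methyl plus C19 oxymethyl) map onto a (Z)-4,4-disubstituted 2-silyloxydiene. One enantioselective, Lewis-acid-catalysed Diels–Alder reaction therefore closes ring A, forms both bonds and fixes C10 and C4 absolutely, leaving carbonyls at C6 and C9 and an enol ether at C2 as handles. The diene is a triisopropylsilyl enol ether carrying a TBDPS-protected allylic alcohol.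

Key step: step 7

Locants: labdane numbering is used (ring A = C1–C5 and C10; ring B = C5–C10; C11/C12 side-chain methylenes; C13–C16 butenolide; C17 = methyl on C8; C18 = 4α-methyl; C19 = 4β-CH2O; C20 = methyl on C10). β is the face of C20.

Assumption: the sense of induction of the oxazaborolidinium catalyst is assigned from its α-C–H···O binding model, which points to the (R)-prolinol series; should adduct 14 prove antipodal, the (S)-series catalyst is used with no other change.

Two design choices:
- The diene carries TIPS (enol ether) and TBDPS (C19) groups. Both tolerate the strongly acidic boron cation, and the TBDPS ether is a poor ligand for it.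
- The trans ring fusion is not left to enolate equilibration of a 4,4-disubstituted 6-ketone, because peri strain between the 4α-methyl and the C6 carbonyl can favour the cis isomer. Instead the C5 hydrogen is removed (steps 8 and 9) and returned by α-face hydroboration (step 14), which sets C6 at the same time.

Step 1
Reactants: 1 prop-2-yn-1-ol
Product: 2 tert-butyl(diphenyl)(prop-2-yn-1-yloxy)silane
Conditions: TBDPSCl, imidazole, CH2Cl2, 0 °C → rt
Reagents that add atoms: tert-butyl(chloro)diphenylsilane, CC(C)(C)[Si](Cl)(c1ccccc1)c1ccccc1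
Why: Imidazole-promoted O-silylation of a primary alcohol gives a robust, weakly Lewis-basic TBDPS ether that should survive the cationic boron catalyst of step 7.

Step 2
Reactants: 2 tert-butyl(diphenyl)(prop-2-yn-1-yloxy)silane; 3 methyl chloroformate
Product: 5 methyl 4-[(tert-butyldiphenylsilyl)oxy]but-2-ynoate, via lithium acetylide 4 (not isolated)
Conditions: n-BuLi, THF, −78 °C; then ClCO2Me, −78 → 0 °C
Reagents that add atoms: none
Why: Deprotonation of the terminal alkyne and C-acylation of the acetylide by the chloroformate (acetylide carboxylation) is routine for silyl propargyl ethers.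

Step 3
Reactants: 5 methyl 4-[(tert-butyldiphenylsilyl)oxy]but-2-ynoate
Product: 7 methyl (Z)-4-[(tert-butyldiphenylsilyl)oxy]-3-methylbut-2-enoate, via alkenyl(methyl)cuprate 6 (not isolated)
Conditions: Me2CuLi (from CuI and 2 MeLi), THF, −78 °C; MeOH then aq. NH4Cl at −78 °C
Reagents that add atoms: lithium dimethylcuprate, [Li+].C[Cu-]C
Why: Syn-carbocupration of the ynoate (Gilman conjugate addition) and cold protonation of the configurationally stable alkenylcuprate place methyl and hydrogen cis, so the CH2OSi group ends cis to the ester (Z).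

Step 4
Reactants: 7 methyl (Z)-4-[(tert-butyldiphenylsilyl)oxy]-3-methylbut-2-enoate
Product: 8 (Z)-4-[(tert-butyldiphenylsilyl)oxy]-N-methoxy-N,3-dimethylbut-2-enamide
Conditions: MeNH(OMe)·HCl, i-PrMgCl, THF, −20 → 0 °C
Reagents that add atoms: N,O-dimethylhydroxylamine hydrochloride, CNOC.Cl
Why: Aminolysis of the ester by the chloromagnesium amide of N,O-dimethylhydroxylamine (Weinreb amide formation) runs at low temperature and should leave the trisubstituted Z-alkene untouched.

Step 5
Reactants: 8 (Z)-Weinreb amide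
Product: 10 (Z)-5-[(tert-butyldiphenylsilyl)oxy]-4-methylpent-3-en-2-one, via magnesium chelate 9 (not isolated)
Conditions: MeMgBr, THF, 0 °C; aq. NH4Cl
Reagents that add atoms: methylmagnesium bromide, C[Mg]Br
Why: In the Weinreb ketone synthesis the chelated tetrahedral adduct stops the Grignard addition at the methyl ketone, and the near-neutral work-up should preserve the Z-geometry.

Step 6
Reactants: 10 (Z)-enone
Product: 12 (Z)-5-[(tert-butyldiphenylsilyl)oxy]-4-methyl-2-[(triisopropylsilyl)oxy]penta-1,3-diene, via lithium dienolate 11 (not isolated)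
Conditions: LDA (LiN(i-Pr)2), THF, −78 °C; TIPSOTf, −78 → 0 °C; Et3N-buffered work-up
Reagents that add atoms: triisopropylsilyl trifluoromethanesulfonate, CC(C)[Si](OS(=O)(=O)C(F)(F)F)(C(C)C)C(C)C
Why: Kinetic deprotonation at the α'-methyl group and O-silylation of the cross-conjugated enolate (kinetic silyl enol ether formation) give the 2-silyloxydiene without touching the γ-positions, so the Z-alkene is retained.

Step 7
Reactants: 12 (Z)-silyloxydiene; 13 2,6-dimethyl-1,4-benzoquinone
Product: 14 cis-fused Diels–Alder adduct (C2=C3 TIPS enol ether; 7-ene-6,9-dione; 4α-methyl; 4β-CH2OTBDPS; 5β-H; 10β-methyl)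
Conditions: (R)-B-(o-tolyl)oxazaborolidine from (R)-α,α-diphenylprolinol and o-tolylboronic acid, protonated with HNTf2 (20 mol%), CH2Cl2, −78 → −40 °C; Et3N quench
Reagents that add atoms: none
Why: The protonated oxazaborolidine binds the unhindered C6 carbonyl of 13 at the lone pair syn to C5–H, so the methyl-bearing C10 becomes the electrophilic β-carbon, and the siloxy-activated terminus C1 of 12 bonds to C10 while the disubstituted terminus C4 bonds to C5 in an endo, suprafacial and probably asynchronous [4+2] cycloaddition. The closest known reaction type is the cationic oxazaborolidine-catalysed Diels–Alder reaction of methylated benzoquinones with 2-silyloxybutadienes, supported by Lewis-acid-promoted cycloadditions of 4,4-disubstituted 2-silyloxydienes. Ring A is closed as a cyclohexene by this [4+2] mode, with both σ-bonds (C1–C10 and C4–C5) formed in the one operation. C10 and C5 should emerge cis because addition across the quinone C=C is suprafacial, C4 is fixed relative to C10 by the endo orientation together with the Z-geometry of 12 (the inside CH2OTBDPS group ends cis to the C10 methyl), and the absolute configuration is dictated by the catalyst, whose aryl group covers one face of the bound quinone. The step needs regioselectivity and endo selectivity: the former is secured by carbonyl-selective coordination reinforced by the polarisation of the siloxydiene, the latter by secondary overlap with the quinone carbonyls and by the preference of the bulky C4 terminus to meet the hydrogen-bearing C5. The C5 centre formed here is provisional and is reset in step 14.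

Step 8
Reactants: 14 cis-fused adduct
Product: 16 6-triflyloxy-2,5,7-trien-9-one, via lithium dienolate 15 (not isolated)
Conditions: LiN(SiMe3)2, THF, −78 °C; Comins' reagent, −78 → −20 °C
Reagents that add atoms: N-(5-chloropyridin-2-yl)bis(trifluoromethanesulfonyl)imide (Comins' reagent), O=S(=O)(N(c1ccc(Cl)cn1)S(=O)(=O)C(F)(F)F)C(F)(F)F
Why: The ring-fusion hydrogen at C5 is the only sp3 α-hydrogen of the C6 carbonyl, so kinetic lithium-amide enolisation and O-sulfonylation (enol triflate formation) should remove the cis-configured C5 centre regiospecifically.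

Step 9
Reactants: 16 dienyl triflate
Product: 17 2,5,7-trien-9-one (C6–H)
Conditions: Pd(OAc)2 (5 mol%), PPh3, n-Bu3N, HCO2H, DMF, 60 °C
Reagents that add atoms: none
Why: Palladium-catalysed formate reduction of an alkenyl triflate (oxidative addition, formate decarboxylation, reductive elimination) replaces the C6 triflate by hydrogen and leaves the linearly conjugated 5,7-dien-9-one.

Step 10
Reactants: 17 dienone
Product: 19 9-triflyloxy-2,5,8-triene, via lithium enolate 18 (not isolated)
Conditions: L-Selectride (LiBH(s-Bu)3), THF, −78 °C; Comins' reagent, −78 → 0 °C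
Reagents that add atoms: N-(5-chloropyridin-2-yl)bis(trifluoromethanesulfonyl)imide (Comins' reagent), O=S(=O)(N(c1ccc(Cl)cn1)S(=O)(=O)C(F)(F)F)C(F)(F)F
Why: Conjugate hydride addition at the unsubstituted C7 (1,2-attack at the neopentyl C9 carbonyl and 1,6-attack at the fully substituted C5 being blocked) gives the C8=C9 enolate regiospecifically, and O-triflation traps it (conjugate reduction–enolate triflation).

Step 11
Reactants: 19 silyl enol ether
Product: 20 9-triflyloxy-5,8-dien-2-one
Conditions: aq. HCl (2 M), THF, 0 °C → rt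
Reagents that add atoms: none
Why: Acid hydrolysis of the silyl enol ether releases the C2 ketone under conditions that the TBDPS alkyl ether, the enol triflate and the skipped diene should tolerate.

Step 12
Reactants: 20 C2 ketone
Product: 21 9-triflyloxy-5,8-dien-2α-ol
Conditions: Al(Oi-Pr)3, i-PrOH/toluene, acetone (5 mol%), reflux, 48 h
Reagents that add atoms: none
Why: A Meerwein–Ponndorf–Verley reduction run under equilibrating (Oppenauer-reversible) conditions should settle on the equatorial 2α-alcohol, because the axial 2β-epimer would suffer two syn-axial contacts with C20 and the C4 CH2OSi group.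

Step 13
Reactants: 21 2α-alcohol
Product: 22 2α-TBS ether
Conditions: TBSCl, imidazole, DMF, rt
Reagents that add atoms: tert-butyl(chloro)dimethylsilane, CC(C)(C)[Si](C)(C)Cl
Why: Imidazole-mediated silylation of the unhindered equatorial alcohol masks C2–OH so that only C6–OH will be free for acetylation.

Step 14
Reactants: 22 Δ5-alkene
Product: 24 trans-fused 6α-alcohol (5α-H), via C6 alkylborane 23 (not isolated)
Conditions: BH3·THF, THF, 0 °C → rt; NaBO3·4H2O, THF/H2O, rt
Reagents that add atoms: sodium perborate tetrahydrate (NaBO3·4H2O), [Na+].[O-]B1OO1.O.O.O.O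
Why: Hydroboration–oxidation of the trisubstituted C5=C6 alkene is anti-Markovnikov and syn from the α-face, the β-face being screened by the axial C20 and C19 groups, so 5α-H (trans fusion) and 6α-OH should be set together as in the hydroboration of Δ5-steroids.

Step 15
Reactants: 24 6α-alcohol
Product: 25 6α-acetate
Conditions: Ac2O, DMAP, pyridine, CH2Cl2, rt
Reagents that add atoms: acetic anhydride, CC(=O)OC(C)=O
Why: DMAP-catalysed acylation esterifies the only free hydroxyl group with retention at C6.

Step 16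
Reactants: 25 enol triflate
Product: 26 9-vinyl-8,11-diene
Conditions: CH2=CHSnBu3, Pd(PPh3)4 (10 mol%), LiCl, CuCl, DMSO, 60 °C
Reagents that add atoms: tributyl(vinyl)stannane, C=C[Sn](CCCC)(CCCC)CCCC
Why: Stille coupling under the CuCl-accelerated conditions used for hindered partners replaces the triflate by vinyl and keeps the tetrasubstituted C8=C9 alkene in place.

Step 17
Reactants: 26 vinyl diene; 27 4-bromofuran-2(5H)-one
Product: 29 bis-silyl ether of the target, via B-alkyl-9-BBN 28 (not isolated)
Conditions: 9-BBN, THF, rt; then 27, Pd(dppf)Cl2 (10 mol%), AsPh3, aq. K3PO4, DMF, rt → 45 °C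
Reagents that add atoms: none
Why: 9-BBN hydroborates only the monosubstituted vinyl group at its terminus, and the primary alkylborane undergoes B-alkyl Suzuki–Miyaura coupling at the β-bromo enoate carbon of the butenolide.

Step 18
Reactants: 29 bis-silyl ether
Product: 30 target
Conditions: HF·pyridine, pyridine, THF, 0 °C → rt
Reagents that add atoms: none
Why: Fluoride-mediated desilylation under buffered acidic conditions should remove both silyl ethers while the acetate, the butenolide and the tetrasubstituted alkene stay intact.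

Compound list
1 | prop-2-yn-1-ol | C#CCO | starting material
2 | tert-butyl(diphenyl)(prop-2-yn-1-yloxy)silane | C#CCO[Si](c1ccccc1)(c1ccccc1)C(C)(C)C | intermediate
3 | methyl chloroformate | COC(=O)Cl | starting material
4 | lithium acetylide of 2 | [Li]C#CCO[Si](c1ccccc1)(c1ccccc1)C(C)(C)C | intermediate
5 | methyl 4-[(tert-butyldiphenylsilyl)oxy]but-2-ynoate | COC(=O)C#CCO[Si](c1ccccc1)(c1ccccc1)C(C)(C)C | intermediate
6 | lithium alkenyl(methyl)cuprate from syn-carbocupration of 5 (Cu cis to the new methyl) | COC(=O)/C([Cu-]C)=C(/C)CO[Si](c1ccccc1)(c1ccccc1)C(C)(C)C.[Li+] | intermediate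
7 | methyl (Z)-4-[(tert-butyldiphenylsilyl)oxy]-3-methylbut-2-enoate | COC(=O)/C=C(/C)CO[Si](c1ccccc1)(c1ccccc1)C(C)(C)C | intermediate
8 | (Z)-4-[(tert-butyldiphenylsilyl)oxy]-N-methoxy-N,3-dimethylbut-2-enamide | CON(C)C(=O)/C=C(/C)CO[Si](c1ccccc1)(c1ccccc1)C(C)(C)C | intermediate
9 | bromomagnesium alkoxide (tetrahedral adduct of MeMgBr and 8) | CON(C)C(C)(O[Mg]Br)/C=C(/C)CO[Si](c1ccccc1)(c1ccccc1)C(C)(C)C | intermediate
10 | (Z)-5-[(tert-butyldiphenylsilyl)oxy]-4-methylpent-3-en-2-one | CC(=O)/C=C(/C)CO[Si](c1ccccc1)(c1ccccc1)C(C)(C)C | intermediate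
11 | lithium cross-conjugated dienolate of 10 | [Li]OC(=C)/C=C(/C)CO[Si](c1ccccc1)(c1ccccc1)C(C)(C)C | intermediate
12 | (Z)-5-[(tert-butyldiphenylsilyl)oxy]-4-methyl-2-[(triisopropylsilyl)oxy]penta-1,3-diene | C=C(O[Si](C(C)C)(C(C)C)C(C)C)/C=C(/C)CO[Si](c1ccccc1)(c1ccccc1)C(C)(C)C | intermediate
13 | 2,6-dimethyl-1,4-benzoquinone | CC1=CC(=O)C=C(C)C1=O | starting material
14 | cis-fused adduct: 19-(TBDPS-oxy)-2-(TIPS-oxy)-4α,8,10β-trimethyl-5β-H-decal-2,7-diene-6,9-dione | O=C1C=C(C)C(=O)[C@@]2(C)CC(O[Si](C(C)C)(C(C)C)C(C)C)=C[C@](C)(CO[Si](c3ccccc3)(c3ccccc3)C(C)(C)C)[C@@H]12 | intermediate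
15 | lithium 5(6)-dienolate of 14 (O6–Li) | O=C1C(C)=CC(O[Li])=C2[C@@](C)(CO[Si](c3ccccc3)(c3ccccc3)C(C)(C)C)C=C(O[Si](C(C)C)(C(C)C)C(C)C)C[C@]12C | intermediate
16 | 6-triflyloxy-19-(TBDPS-oxy)-2-(TIPS-oxy)-4α,8,10β-trimethyldecal-2,5,7-trien-9-one | O=C1C(C)=CC(OS(=O)(=O)C(F)(F)F)=C2[C@@](C)(CO[Si](c3ccccc3)(c3ccccc3)C(C)(C)C)C=C(O[Si](C(C)C)(C(C)C)C(C)C)C[C@]12C | intermediate
17 | 19-(TBDPS-oxy)-2-(TIPS-oxy)-4α,8,10β-trimethyldecal-2,5,7-trien-9-one | O=C1C(C)=CC=C2[C@@](C)(CO[Si](c3ccccc3)(c3ccccc3)C(C)(C)C)C=C(O[Si](C(C)C)(C(C)C)C(C)C)C[C@]12C | intermediate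
18 | lithium 8(9)-enolate (2,5,8-triene; O9–Li) | [Li]OC1=C(C)CC=C2[C@@](C)(CO[Si](c3ccccc3)(c3ccccc3)C(C)(C)C)C=C(O[Si](C(C)C)(C(C)C)C(C)C)C[C@]12C | intermediate
19 | 9-triflyloxy-19-(TBDPS-oxy)-2-(TIPS-oxy)-4α,8,10β-trimethyldecal-2,5,8-triene | O=S(=O)(OC1=C(C)CC=C2[C@@](C)(CO[Si](c3ccccc3)(c3ccccc3)C(C)(C)C)C=C(O[Si](C(C)C)(C(C)C)C(C)C)C[C@]12C)C(F)(F)F | intermediate
20 | 9-triflyloxy-19-(TBDPS-oxy)-4α,8,10β-trimethyldecal-5,8-dien-2-one | O=S(=O)(OC1=C(C)CC=C2[C@@](C)(CO[Si](c3ccccc3)(c3ccccc3)C(C)(C)C)CC(=O)C[C@]12C)C(F)(F)F | intermediate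
21 | 9-triflyloxy-19-(TBDPS-oxy)-4α,8,10β-trimethyldecal-5,8-dien-2α-ol | O=S(=O)(OC1=C(C)CC=C2[C@@](C)(CO[Si](c3ccccc3)(c3ccccc3)C(C)(C)C)C[C@H](O)C[C@]12C)C(F)(F)F | intermediate
22 | 2α-(TBS-oxy) ether of 21 | O=S(=O)(OC1=C(C)CC=C2[C@@](C)(CO[Si](c3ccccc3)(c3ccccc3)C(C)(C)C)C[C@H](O[Si](C)(C)C(C)(C)C)C[C@]12C)C(F)(F)F | intermediate
23 | 6α-boryl-5α-H alkylborane from 22 | B[C@H]1CC(C)=C(OS(=O)(=O)C(F)(F)F)[C@@]2(C)C[C@@H](O[Si](C)(C)C(C)(C)C)C[C@](C)(CO[Si](c3ccccc3)(c3ccccc3)C(C)(C)C)[C@H]12 | intermediate
24 | trans-fused 9-triflyloxy-2α-(TBS-oxy)-19-(TBDPS-oxy)-4α,8,10β-trimethyl-5α-H-decal-8-en-6α-ol | O[C@H]1CC(C)=C(OS(=O)(=O)C(F)(F)F)[C@@]2(C)C[C@@H](O[Si](C)(C)C(C)(C)C)C[C@](C)(CO[Si](c3ccccc3)(c3ccccc3)C(C)(C)C)[C@H]12 | intermediate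
25 | 6α-acetate of 24 | CC(=O)O[C@H]1CC(C)=C(OS(=O)(=O)C(F)(F)F)[C@@]2(C)C[C@@H](O[Si](C)(C)C(C)(C)C)C[C@](C)(CO[Si](c3ccccc3)(c3ccccc3)C(C)(C)C)[C@H]12 | intermediate
26 | 6α-acetoxy-2α-(TBS-oxy)-19-(TBDPS-oxy)-13,14,15,16-tetranorlabda-8,11-diene (9-vinyl compound) | CC(=O)O[C@H]1CC(C)=C(C=C)[C@@]2(C)C[C@@H](O[Si](C)(C)C(C)(C)C)C[C@](C)(CO[Si](c3ccccc3)(c3ccccc3)C(C)(C)C)[C@H]12 | intermediate
27 | 4-bromofuran-2(5H)-one | O=C1C=C(Br)CO1 | starting material
28 | 12-(9-borabicyclo[3.3.1]nonan-9-yl) alkylborane from 26 | CC(=O)O[C@H]1CC(C)=C(CCB2C3CCCC2CCC3)[C@@]2(C)C[C@@H](O[Si](C)(C)C(C)(C)C)C[C@](C)(CO[Si](c3ccccc3)(c3ccccc3)C(C)(C)C)[C@H]12 | intermediate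
29 | 6α-acetoxy-2α-(TBS-oxy)-19-(TBDPS-oxy)labda-8,13-dien-15,16-olide | CC(=O)O[C@H]1CC(C)=C(CCC2=CC(=O)OC2)[C@@]2(C)C[C@@H](O[Si](C)(C)C(C)(C)C)C[C@](C)(CO[Si](c3ccccc3)(c3ccccc3)C(C)(C)C)[C@H]12 | intermediate
30 | 6α-acetoxy-2α,19-dihydroxylabda-8,13-dien-15,16-olide (CNP0231903.1) | CC(=O)O[C@H]1CC(C)=C(CCC2=CC(=O)OC2)[C@@]2(C)C[C@@H](O)C[C@](C)(CO)[C@H]12 | target

Total step count: 18. Longest linear sequence: 18 steps (1 → 30); 13 and 27 are purchased.

Steps most likely to fail

Step 7. The congested Z-diene may react sluggishly, the cycloaddition may stall after the first C–C bond, or endo control may be lost through rotation in a zwitterionic intermediate. The fallback sets out from 12 and 13 and returns at 14, and it separates the two bond formations as a double Mukaiyama–Michael sequence. The same catalyst at −78 °C with an early quench should give the open-chain adduct, the 6-silyloxy dienone F1 (silyl transferred to O6), which is isolated. Treatment with Me2AlCl in CH2Cl2 at −78 → −20 °C should then close ring A by intramolecular Mukaiyama–Michael addition of C5 to C4, with silyl transfer to O2 giving 14.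

Step 10. Hydride may be delivered 1,2 or 1,6 instead of 1,4, or the crowded tetrasubstituted enolate may be triflated incompletely in the presence of the borane by-product. The fallback sets out from 17 and returns at 19. Copper hydride-catalysed conjugate hydrosilylation ([(Ph3P)CuH]6 cat., PhMe2SiH, toluene, rt) should give the C9 dimethylphenylsilyl enol ether F2, which is isolated. MeLi in THF at 0 °C then releases the boron-free lithium enolate 18, and Comins' reagent converts it into 19.

Step 17. The base-sensitive bromobutenolide may be hydrolysed before transmetalation, or slow coupling may lead to protodeboronation of the alkylborane. The fallback sets out from 26 through borane 28 and returns at 29. Coupling of 28 with 3-bromofuran under the same B-alkyl Suzuki conditions should give the base-stable 3-furyl compound F3. Photo-oxygenation of the furan (O2, rose bengal, hν, i-Pr2NEt, CH2Cl2, −78 °C), which is expected to outpace any ene reaction of the shielded C8=C9 alkene, should give the γ-hydroxybutenolide F4 regioselectively. Reduction of F4 with NaBH4 in MeOH at 0 °C and relactonisation of the hydroxy acid then give 29.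

Further compounds
F1 | step 7 | open-chain Mukaiyama–Michael adduct: (Z)-enone side chain on C10 of the 6-(TIPS-oxy)-8,10-dimethylcyclohexa-5,7-dien-9-one | CC1=CC(O[Si](C(C)C)(C(C)C)C(C)C)=C[C@](C)(CC(=O)/C=C(/C)CO[Si](c2ccccc2)(c2ccccc2)C(C)(C)C)C1=O
F2 | step 10 | C9 dimethylphenylsilyl enol ether (2,5,8-triene) | C[Si](C)(c1ccccc1)OC1=C(C)CC=C2[C@@](C)(CO[Si](c3ccccc3)(c3ccccc3)C(C)(C)C)C=C(O[Si](C(C)C)(C(C)C)C(C)C)C[C@]12C
F3 | step 17 | 3-furyl compound: 6α-acetoxy-2α-(TBS-oxy)-19-(TBDPS-oxy)-15,16-epoxylabda-8,13(16),14-triene | CC(=O)O[C@H]1CC(C)=C(CCc2ccoc2)[C@@]2(C)C[C@@H](O[Si](C)(C)C(C)(C)C)C[C@](C)(CO[Si](c3ccccc3)(c3ccccc3)C(C)(C)C)[C@H]12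
F4 | step 17 | γ-hydroxybutenolide (16-hydroxy-15,16-olide, epimers at C16) | CC(=O)O[C@H]1CC(C)=C(CCC2=CC(=O)OC2O)[C@@]2(C)C[C@@H](O[Si](C)(C)C(C)(C)C)C[C@](C)(CO[Si](c3ccccc3)(c3ccccc3)C(C)(C)C)[C@H]12
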